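(The numbers in the tables were generated by integration with made-up constants.)

Start at the early times and compare flasks by how long each takes to reach one fraction of its charge, not by their curves.

| setting | Sunday's | Tuesday's | Wednesday's | Friday's | Saturday's |
|---|---|---|---|---|---|
| starting material | 0.0500 M | 0.150 M | 0.0500 M | 0.0500 M | 0.0500 M |
| partner | 0.100 M | 0.100 M | 0.100 M | 0.150 M | 0.300 M |
| product |  |  | 0.0250 M |  |  |
| time |  |  |  |  | 28 min |

| run | time / min | [product] / M |
|---|---|---|
| Sunday's run | 1.1 | 0.0036 |
| Sunday's run | 2.1 | 0.0067 |
| Sunday's run | 4.1 | 0.0129 |
| Sunday's run | 7.7 | 0.0200 |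
| Sunday's run | 15 | 0.0298 |
| Sunday's run | 28 | 0.0374 |
| Tuesday's run | 1.1 | 0.0067 |
| Tuesday's run | 2.1 | 0.0126 |
| Tuesday's run | 4.1 | 0.0216 |
| Tuesday's run | 7.7 | 0.0342 |
| Tuesday's run | 15 | 0.0516 |
| Tuesday's run | 28 | 0.0658 |
| Wednesday's run | 1.1 | 0.0289 |
| Wednesday's run | 2.1 | 0.0318 |
| Wednesday's run | 4.1 | 0.0370 |
| Wednesday's run | 7.7 | 0.0443 |
| Wednesday's run | 15 | 0.0543 |
| Wednesday's run | 28 | 0.0617 |
| Friday's run | 1.1 | 0.0051 |
| Friday's run | 2.1 | 0.0108 |
| Friday's run | 4.1 | 0.0178 |
| Friday's run | 7.7 | 0.0278 |
| Friday's run | 15 | 0.0384 |
| Friday's run | 28 | 0.0428 |

(readings scatter by 4 × 10⁻⁴ M)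

- Overall: starting material + partner -> product.
- Constant volume, constant temperature.
- A reading of a species includes what of it is bound.
- "The second partner" is partner.
- An order is taken over about fifteen percent of the charge, up and down.

1. the power of [partner] that the first rate follows, about the charge of the Sunday's run; measure it at two percent of starting material made into product
2. the power of [starting material] that the first rate follows, about the charge of the Sunday's run; measure it at two percent of starting material made into product (one fixed amount of product, the same in the runs compared)
3. product in the Saturday's run at 28 min, as a share of the starting material charged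

Use the bench rule first: with partner in excess, treat the run as pseudo-first-order, so that more partner rescales the time axis and leaves the shape of the curve alone. Test it on Sunday's and Friday's runs, which share one charge of starting material (the limiting reagent).

Sunday's run reaches 40.0% of the charge at 7.7 min.
Friday's run reaches it, interpolated, at 4.89 min.
Ratio of times: 1.57.
Order in partner, read at that fraction: 1.12.

Take this 1.57 as the clock factor, the time Sunday's run needs for a fraction of the charge divided by the time Friday's run needs for the same fraction. It is a ratio of mean rates with time divided out. Apply the same division to Sunday's and Tuesday's runs at nearly equal product, about a quarter of Sunday's charge, and the chord order in starting material reads 0.609 between charges of 0.0500 M and 0.150 M.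

Now find the border. Friday's run at 15 min and Sunday's run at 28 min stand near 74.8% of the charge, so the factor reads 1.87 there, later in the run and larger than early on. The partner-to-starting-material ratio is 2.00 on Sunday and 3.00 on Friday, below the 10-fold excess the rule assumes. By those readings and the overall equation, Sunday's run has used 37.4% of its partner at 28 min and Friday's run 25.6% at 15 min, more on Sunday.

Commit to a figure for Saturday's run anyway, calling the shortfall the fraction of the charge not standing as product:

Saturday's clock against Friday's: 2.17.
Saturday's 28 min count as 60.8 min on Friday's clock.
Friday's shortfall at 28 min: 14.4%, falling at 0.0367 min⁻¹.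
Carrying that fall onward gives 95.7% product.

The forecast gives 0.95 (0.8 to 1.1) for the order in partner, 0.7 (0.55 to 0.85) for the order in starting material and 93% (84% to 98%) for Saturday's product, the last as “roughly 93% conversion, limited by that loss”. My product figure stands above its figure, my partner order above its order, and my chord order below its local order.

Saturday's run gives 93.9% at 28 min, and the first rate about Sunday's charge follows orders of 1.1 in partner and 0.61 in starting material.

    2 partner ⇌ reagent dimer, settled at all times (72.20 L mol⁻¹)
    starting material + reagent dimer → product + partner (5.790 L mol⁻¹ min⁻¹)
    2 starting material ⇌ idle substrate dimer, settled at all times (70.60 L mol⁻¹)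
    2 starting material → homo dimer (2.376 L mol⁻¹ min⁻¹)

Saturday's product lies 1.8 percentage points under my figure. Where 2% of Sunday's charge has turned, Friday's rate is 1.6 times Sunday's. Divide Sunday's time to a quarter of its charge, 4.36 min, by the clock factor and Friday's run falls due at that fraction at 2.78 min; it stands there at 2.66 min.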